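The rate constants are hidden from you, but the runs can stand in for them.

| flask | substrate | solid reagent | remark | time |
|---|---|---|---|---|
| winter | 1 M | 0.70 M | the very flask that is asked about, followed so far |  |
| dawn | 1 M | 1.4 M | run made earlier |  |
| flask | 1.0 M | 0.700 M |  | 8.0 h |

- winter (time / h: target / %, side product / %): 0.333: 1, 1; 1.00: 11, 2; 2.00: 24, 3; 3.00: 34, 9; 4.00: 38, 10
- dawn (time / h: target / %, side product / %): 1.50: 16, 3; 3.00: 34, 10; 5.00: 51, 9; 6.00: 58, 12; 8.00: 63, 20

(readings scatter by 2 percentage points)

1. at 8.0 h, what has stopped the reaction, if anything has (for what has run out or reacted, a solid counts together with what of it has only dissolved) (forward and back rates have come level / it is still moving / all of the substrate has reacted / the coupling partner has run out first)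
2. how much target there is at 8.0 h, in percent of the substrate charged
3. how much side product there is at 8.0 h, in percent of the substrate charged

The winter and dawn runs both read 34 % target at 3.00 h, though dawn holds twice the solid reagent, so up to that time the pace seems not to follow the solid charged. I therefore take dawn as showing what the winter flask wants. Assume, unproven, that each product takes one coupling partner, which comes from the dissolving solid:

N = (target + side product, dawn at 8.00 h) × c(substrate) / c(solid reagent) = 1.19

This demand number is the partner wanted by that time per partner charged. It stands above one, so the solid is the limiting reagent, and on that assumption the products together should stop at 70.0 % of the substrate.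

N says that the ceiling counts, but not when it comes. Dawn read that total at 6.00 h, but in the winter flask, once the solid is gone, the dissolved partner should fall, and the rate with it. I expect the winter flask still moving at 8.0 h, below the ceiling. With the target share read from dawn at 8.00 h, 75.9 %, I reckon winter target at 8.0 h should stay under 53.1 %.

The forecast gives 55 % target, 15 % side product and this ending: the coupling partner has run out first, “with the partner essentially spent”. We part on that ending and on target.

    substrate + coupling partner ⇌ intermediate A (K = 0.430 M⁻¹, k = 3.50 × 10⁻⁴ M⁻¹ s⁻¹)
    intermediate A → side product (k = 1.70 × 10⁻⁴ s⁻¹)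
    substrate + coupling partner ⇌ intermediate B (K = 1.00 M⁻¹, k = 7.90 × 10⁻⁴ M⁻¹ s⁻¹)
    intermediate B ⇌ intermediate C (K = 5.80, k = 3.70 × 10⁻⁴ s⁻¹)
    intermediate B ⇌ intermediate D (K = 0.200, k = 1.20 × 10⁻⁴ s⁻¹)
    intermediate C → target (k = 0.00560 s⁻¹)
    solid reagent ⇌ coupling partner, rate k7*(cs7 - [coupling partner]) while solid is left; crystals form when [coupling partner] > cs7 (solubility = 0.230 M, k = 0.00760 s⁻¹)

The flask gives 51.8 % target and 12.5 % side product, 64.3 % together, and it is still moving: 0.0390 M coupling partner remains at 8.00 h. The neighbour flask with 2.8 M of solid reagent has, with dawn's products, N = 0.296, below one, so 70.4 % of its charge should stay out of the products. At 8.00 h it holds 61.6 % as solid, 0.229 M dissolved and 1.66 % of its charge in intermediates A to D, together 71.4 % of its charge, with 64.3 % target.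

The readings were computed from invented constants.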